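**Plan**

Numbering: ring A (cyclopentane) is C1(Me)–C2–C3–C4(i-Pr)–C5(OH); ring B (cycloheptane) is C5–C6–C7–C8(Me,OH)–C9(OAr)–C10–C1.
Enabling feature: C5 carries an oxygen and the one-carbon branch C6, and it is bonded to quaternary C1, which carries the branch C10–C9. With C6 as CO2H and C10=C9 as vinyl, the unit C6–C5–C1–C10=C9 is a 2-alkoxypent-4-enoic acid. Because C2–C3–C4 of ring A already ties C1 to C5, the matching allyl ester is a nine-membered lactone.
Cuts, in retrosynthetic order: anisoyl–O9; the C8 and C9 oxygens back to a C8=C9 alkene; C8=C9 (metathesis); C6–C7 (methallyl plus C5/C6 spiro-epoxide); the extra CH2 on C9; C1–C5 ([3,3]); lactone C6–O; C4–C5 (glyoxylate-ene).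
Forward: the ene reaction joins the chain, the chain is tied into the lactone, the lactone is contracted to ring A, and metathesis closes ring B last.
Stereochemistry: C4 comes from the BINOL–titanium catalyst. C1 and C5 come from an enforced boat and from allylic strain at C4. C9 comes from epoxidation directed by the C5 hydroxyl, and C8 from anti opening of that epoxide by water.

Key step: step 6

Assumption: the titanium complex of (S)-BINOL is taken to give the syn ene adduct of 2S,3R configuration, the mirror image of the 2R/syn sense associated with (R)-BINOL; only the 3R centre (C4) survives the route, and should the sense at C4 prove opposite, (R)-BINOL would be used with nothing else changed.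

**Route**

Step 1
Reactants: 1 neryl acetate [(2Z)-3,7-dimethylocta-2,6-dien-1-yl acetate]; 2 ethyl glyoxylate
Product: 3 ethyl (2S,3R,6Z)-8-acetoxy-2-hydroxy-6-methyl-3-(prop-1-en-2-yl)oct-6-enoate
Conditions: (S)-BINOL (10 mol %), TiCl2(O-i-Pr)2 (10 mol %), 4 Å molecular sieves, CH2Cl2, −30 → 0 °C; chromatographic removal of the anti isomer
Reagents that add atoms: none
Why: In this catalytic asymmetric glyoxylate-ene (carbonyl-ene) reaction the electron-rich remote trisubstituted alkene should react ahead of the acetoxy-deactivated allylic alkene, the aldehyde carbon bonds to its CH terminus (C4–C5) with hydrogen transfer from a geminal methyl, and the BINOL–titanium complex fixes the aldehyde face and, through the syn-selective cyclic transition state, C4 as R, while the anti isomer carries the opposite C4 and must be removed before C5 is flattened.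

Step 2
Reactants: 3 ethyl (2S,3R,6Z)-8-acetoxy-2-hydroxy-6-methyl-3-(prop-1-en-2-yl)oct-6-enoate
Product: 4 ethyl (2S,3R,6Z)-8-acetoxy-2-hydroxy-6-methyl-3-(propan-2-yl)oct-6-enoate
Conditions: H2 (1 atm), RhCl(PPh3)3 (5 mol %), toluene–EtOH, rt
Reagents that add atoms: none
Why: Homogeneous hydrogenation with RhCl(PPh3)3 should saturate the unhindered 1,1-disubstituted isopropenyl group much faster than the trisubstituted (Z)-alkene and leave the allylic acetate alone, with no stereocentre formed or disturbed.

Step 3
Reactants: 4 ethyl (2S,3R,6Z)-8-acetoxy-2-hydroxy-6-methyl-3-(propan-2-yl)oct-6-enoate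
Product: 5 ethyl (2S,3R,6Z)-8-acetoxy-2-(methoxymethoxy)-6-methyl-3-(propan-2-yl)oct-6-enoate
Conditions: MOMCl, i-Pr2NEt, CH2Cl2, 0 °C → reflux
Reagents that add atoms: chloromethyl methyl ether, COCCl
Why: O-alkylation of the secondary carbinol gives an acetal ether that withstands the strong bases, hydrides and boranes ahead, is small enough for the crowded C5 of later intermediates and offers a chelating oxygen for the enolisation.

Step 4
Reactants: 5 ethyl (2S,3R,6Z)-8-acetoxy-2-(methoxymethoxy)-6-methyl-3-(propan-2-yl)oct-6-enoate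
Product: 6 (2S,3R,6Z)-8-hydroxy-2-(methoxymethoxy)-6-methyl-3-(propan-2-yl)oct-6-enoic acid
Conditions: LiOH·H2O, THF–H2O, 40 °C; then 1 M HCl to pH 4, 0 °C
Reagents that add atoms: lithium hydroxide, [Li+].[OH-]
Why: Saponification cleaves the acetate and the ethyl ester in one operation and cautious acidification frees the hydroxy acid without loss of the acetal, any epimerisation at C5 being harmless because that centre is flattened in step 6 and C4 is not acidic.

Step 5
Reactants: 6 (2S,3R,6Z)-8-hydroxy-2-(methoxymethoxy)-6-methyl-3-(propan-2-yl)oct-6-enoic acid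
Product: 8 (3S,4R,7Z)-3-(methoxymethoxy)-7-methyl-4-(propan-2-yl)oxacyclonon-7-en-2-one, via mixed anhydride 7 (not isolated)
Conditions: 2-methyl-6-nitrobenzoic anhydride (MNBA), DMAP, toluene, syringe-pump addition of 6 over 16 h (final 1 mM), rt → 40 °C
Reagents that add atoms: none
Why: In this Shiina macrolactonisation MNBA turns the acid into mixed anhydride 7, DMAP passes the acyl group to the primary allylic hydroxyl, and slow addition at high dilution together with the (Z)-alkene and the two branches that fold the chain should favour the nine-membered ring over oligomers without touching a stereocentre.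

Step 6
Reactants: 8 (3S,4R,7Z)-3-(methoxymethoxy)-7-methyl-4-(propan-2-yl)oxacyclonon-7-en-2-one
Product: 11 (1S,2R,5R)-5-ethenyl-1-(methoxymethoxy)-5-methyl-2-(propan-2-yl)cyclopentane-1-carboxylic acid, via silyl ketene acetal 9 (not isolated), via trimethylsilyl ester 10 (not isolated)
Conditions: LiN(SiMe3)2, Me3SiCl–Et3N, THF, −78 °C → rt; toluene, 90 °C; then 0.5 M HCl, 0 °C
Reagents that add atoms: none
Why: LiN(SiMe3)2 removes the C5–H of 8 in the presence of Me3SiCl, and because C4 and the ring oxygen must stay cis on the new endocyclic C5=C6 bond (the arrangement that lithium chelation by the MOM oxygen also favours) only the (Z)-silyl ketene acetal 9 can form; on warming it undergoes the [3,3]-sigmatropic shift of the array C5=C6–O–C9–C10=C1, an Ireland–Claisen rearrangement run as the known four-atom ring contraction of unsaturated medium-ring lactones. Ring A is closed transannularly by the C1–C5 bond, the chain C2–C3–C4 that links both termini becoming the rest of the cyclopentane while C6 and C10=C9 leave the ring as carboxyl and vinyl branches. A three-atom link between two (Z)-placed termini cannot span a chair, so the shift is confined to a boat in which C4/C2, OMOM/CH3 and C6/C10 are eclipsed pairs, and this sets C5 and C1 relative to each other with oxygen cis to methyl and carboxyl cis to vinyl. The face, and with it the absolute configuration C1 (R) and C5 (S), is set by C4: allylic 1,3-strain with the ring oxygen keeps C4–H in the plane of the ketene acetal, which turns the isopropyl group away from C6 and places it cis to the C5 oxygen. The step needs O- rather than C-silylation and trapping faster than breakdown of the enolate, which the in situ Me3SiCl quench at −78 °C should secure, and relief of medium-ring strain drives the shift; cold dilute acid then cleaves silyl ester 10 without harming the MOM ether.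

Step 7
Reactants: 11 (1S,2R,5R)-5-ethenyl-1-(methoxymethoxy)-5-methyl-2-(propan-2-yl)cyclopentane-1-carboxylic acid
Product: 12 [(1S,2R,5R)-5-ethenyl-1-(methoxymethoxy)-5-methyl-2-(propan-2-yl)cyclopentyl]methanol
Conditions: LiAlH4, THF, 0 °C → reflux; H2O/NaOH work-up
Reagents that add atoms: none
Why: Hydride reduction of the hindered carboxylic acid to the neopentyl-type primary alcohol leaves vinyl group and acetal untouched and brings C6 to the oxidation level needed for the later epoxide.

Step 8
Reactants: 12 [(1S,2R,5R)-5-ethenyl-1-(methoxymethoxy)-5-methyl-2-(propan-2-yl)cyclopentyl]methanol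
Product: 13 [(1S,2R,5R)-5-ethenyl-1-(methoxymethoxy)-5-methyl-2-(propan-2-yl)cyclopentyl]methyl 4-methylbenzenesulfonate
Conditions: TsCl, Et3N, DMAP (cat.), CH2Cl2, 0 °C → rt
Reagents that add atoms: 4-methylbenzenesulfonyl chloride, Cc1ccc(cc1)S(=O)(=O)Cl
Why: Sulfonylation of the only free hydroxyl gives a tosylate on a neopentyl-type carbon that resists intermolecular SN2 attack, so it masks the C6 oxygen during the homologation and later serves as the leaving group for epoxide closure.

Step 9
Reactants: 13 [(1S,2R,5R)-5-ethenyl-1-(methoxymethoxy)-5-methyl-2-(propan-2-yl)cyclopentyl]methyl 4-methylbenzenesulfonate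
Product: 15 [(1S,2R,5R)-5-(2-hydroxyethyl)-1-(methoxymethoxy)-5-methyl-2-(propan-2-yl)cyclopentyl]methyl 4-methylbenzenesulfonate, via B-alkyl-9-BBN adduct 14 (not isolated)
Conditions: 9-BBN, THF, rt → 50 °C; then 30 % H2O2, 3 M aq NaOAc, 0 °C → rt
Reagents that add atoms: hydrogen peroxide, OO
Why: Anti-Markovnikov hydroboration–oxidation places boron and then oxygen on the terminal carbon C9 of the vinyl group beside quaternary C1, and the buffered oxidation avoids alkoxide formation that could let the new hydroxyl attack the tosylate.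

Step 10
Reactants: 15 [(1S,2R,5R)-5-(2-hydroxyethyl)-1-(methoxymethoxy)-5-methyl-2-(propan-2-yl)cyclopentyl]methyl 4-methylbenzenesulfonate
Product: 16 [(1S,2R,5R)-1-(methoxymethoxy)-5-methyl-5-(2-oxoethyl)-2-(propan-2-yl)cyclopentyl]methyl 4-methylbenzenesulfonate
Conditions: Dess–Martin periodinane, CH2Cl2, rt
Reagents that add atoms: none
Why: Dess–Martin oxidation stops at the aldehyde under near-neutral conditions that acetal and sulfonate tolerate, and the alpha carbon C10 is a CH2 next to quaternary C1, so nothing can epimerise.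

Step 11
Reactants: 16 [(1S,2R,5R)-1-(methoxymethoxy)-5-methyl-5-(2-oxoethyl)-2-(propan-2-yl)cyclopentyl]methyl 4-methylbenzenesulfonate
Product: 17 [(1S,2R,5R)-1-(methoxymethoxy)-5-methyl-2-(propan-2-yl)-5-(prop-2-en-1-yl)cyclopentyl]methyl 4-methylbenzenesulfonate
Conditions: Ph3PCH3Br, KOt-Bu, THF, 0 °C
Reagents that add atoms: methyltriphenylphosphonium bromide, C[P+](c1ccccc1)(c1ccccc1)c1ccccc1.[Br-]
Why: Wittig methylenation of the C9 aldehyde completes the vinyl-to-allyl homologation, the non-stabilised ylide reacting with the aldehyde far faster than with the neopentyl-type tosylate.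

Step 12
Reactants: 17 [(1S,2R,5R)-1-(methoxymethoxy)-5-methyl-2-(propan-2-yl)-5-(prop-2-en-1-yl)cyclopentyl]methyl 4-methylbenzenesulfonate
Product: 19 (3S,4R,7R)-4-methyl-7-(propan-2-yl)-4-(prop-2-en-1-yl)-1-oxaspiro[2.4]heptane, via hydroxy tosylate 18 (not isolated)
Conditions: HCl (cat., 0.3 M in MeOH), 45 °C; then K2CO3 (excess), rt
Reagents that add atoms: none
Why: Acid-catalysed acetal exchange with methanol frees the tertiary C5 hydroxyl and, after basification in the same flask, its alkoxide displaces the neighbouring tosylate (intramolecular Williamson reaction, 3-exo-tet), the C5–O bond never being broken so that C5 keeps its configuration.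

Step 13
Reactants: 19 (3S,4R,7R)-4-methyl-7-(propan-2-yl)-4-(prop-2-en-1-yl)-1-oxaspiro[2.4]heptane; 20 3-chloro-2-methylprop-1-ene
Product: 22 (1S,2R,5R)-2-methyl-1-(3-methylbut-3-en-1-yl)-5-(propan-2-yl)-2-(prop-2-en-1-yl)cyclopentan-1-ol, via methallylmagnesium chloride 21 (not isolated)
Conditions: 20, Mg, THF, rt; then CuBr·SMe2 (10 mol %), 19, THF, −30 → 0 °C; aq NH4Cl
Reagents that add atoms: none
Why: Copper-catalysed Grignard opening of the 2,2-disubstituted epoxide by SN2 attack at its CH2 terminus forms C6–C7 and frees the C5 hydroxyl with retention because only the C6–O bond breaks, and the symmetrical methallyl nucleophile gives the same product by alpha or gamma attack.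

Step 14
Reactants: 22 (1S,2R,5R)-2-methyl-1-(3-methylbut-3-en-1-yl)-5-(propan-2-yl)-2-(prop-2-en-1-yl)cyclopentan-1-ol
Product: 23 (3R,3aS,8aR)-6,8a-dimethyl-3-(propan-2-yl)-1,2,3,4,5,8-hexahydroazulen-3a-ol (carotol constitution; C8=C9 alkene)
Conditions: second-generation Grubbs catalyst RuCl2(=CHPh)(PCy3)(SIMes) (5 mol %), CH2Cl2 (5 mM), reflux
Reagents that add atoms: none
Why: Ring-closing metathesis of the monosubstituted allyl alkene with the 1,1-disubstituted alkene closes ring B as a cycloheptene with the trisubstituted C8=C9 bond and loss of ethene, helped by the cis placement of both chains on ring A and unaffected by the free tertiary hydroxyl.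

Step 15
Reactants: 23 (3R,3aS,8aR)-6,8a-dimethyl-3-(propan-2-yl)-1,2,3,4,5,8-hexahydroazulen-3a-ol
Product: 24 (1R,4R,5S,8S,9R)-8,9-epoxide of 23 (overview numbering), epoxide oxygen on the same face as the C5 hydroxyl, the C1 methyl and the isopropyl group
Conditions: VO(acac)2 (5 mol %), t-BuOOH (decane solution), CH2Cl2, 0 °C → rt
Reagents that add atoms: tert-butyl hydroperoxide, CC(C)(C)OO
Why: In this hydroxyl-directed vanadium-catalysed epoxidation of a bishomoallylic alcohol the C5 alkoxide binds the metal peroxide and delivers oxygen across ring B to the upper face of C8=C9, which sets C9 as R, whereas an undirected peracid could attack the lower face and give an epoxide that the C5 hydroxyl would open at C8.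

Step 16
Reactants: 24 (1R,4R,5S,8S,9R)-8,9-epoxide of 23
Product: 25 (3R,3aS,6R,7R,8aR)-6,8a-dimethyl-3-(propan-2-yl)decahydroazulene-3a,6,7-triol [(1R,4R,5S,8R,9R)-5,8,9-triol in overview numbering]
Conditions: HClO4 (cat.), THF–H2O (3:1), 0 °C
Reagents that add atoms: water, O
Why: Acid-catalysed epoxide hydrolysis should proceed by borderline SN2 attack of water at the tertiary carbon C8 from the lower face, anti to the breaking C8–O bond, which inverts C8 to R, leaves the C9–O bond intact and gives the trans diol, while the C5 hydroxyl lies on the epoxide face and cannot reach the rear of C8.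

Step 17
Reactants: 25 (3R,3aS,6R,7R,8aR)-6,8a-dimethyl-3-(propan-2-yl)decahydroazulene-3a,6,7-triol; 26 4-methoxybenzoyl chloride
Product: 27 (1R,3aR,5R,6R,8aS)-6,8a-dihydroxy-3a,6-dimethyl-1-(propan-2-yl)decahydroazulen-5-yl 4-methoxybenzoate (target)
Conditions: 26, Et3N, DMAP (cat.), CH2Cl2, 0 °C → rt
Reagents that add atoms: none
Why: DMAP-catalysed acylation should take place only at the secondary C9 hydroxyl because the C5 and C8 hydroxyls are tertiary and hindered, and no stereocentre is affected.

**Compound list**

1 | neryl acetate | CC(C)=CCC/C(C)=C\COC(C)=O | starting material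
2 | ethyl glyoxylate | CCOC(=O)C=O | starting material
3 | ethyl (2S,3R,6Z)-8-acetoxy-2-hydroxy-6-methyl-3-(prop-1-en-2-yl)oct-6-enoate | CCOC(=O)[C@@H](O)[C@@H](C(C)=C)CC/C(C)=C\COC(C)=O | intermediate
4 | ethyl (2S,3R,6Z)-8-acetoxy-2-hydroxy-6-methyl-3-(propan-2-yl)oct-6-enoate | CCOC(=O)[C@@H](O)[C@@H](C(C)C)CC/C(C)=C\COC(C)=O | intermediate
5 | ethyl (2S,3R,6Z)-8-acetoxy-2-(methoxymethoxy)-6-methyl-3-(propan-2-yl)oct-6-enoate | CCOC(=O)[C@@H](OCOC)[C@@H](C(C)C)CC/C(C)=C\COC(C)=O | intermediate
6 | (2S,3R,6Z)-8-hydroxy-2-(methoxymethoxy)-6-methyl-3-(propan-2-yl)oct-6-enoic acid | OC(=O)[C@@H](OCOC)[C@@H](C(C)C)CC/C(C)=C\CO | intermediate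
7 | mixed anhydride of 6 with 2-methyl-6-nitrobenzoic acid | Cc1cccc([N+](=O)[O-])c1C(=O)OC(=O)[C@@H](OCOC)[C@@H](C(C)C)CC/C(C)=C\CO | intermediate
8 | (3S,4R,7Z)-3-(methoxymethoxy)-7-methyl-4-(propan-2-yl)oxacyclonon-7-en-2-one | O=C1OC/C=C(C)\CC[C@H](C(C)C)[C@@H]1OCOC | intermediate
9 | (2Z,4R,7Z)-3-(methoxymethoxy)-7-methyl-4-(propan-2-yl)-2-(trimethylsilyloxy)-4,5,6,9-tetrahydrooxonine | COCO/C1=C(\O[Si](C)(C)C)OC/C=C(C)\CC[C@@H]1C(C)C | intermediate
10 | trimethylsilyl (1S,2R,5R)-5-ethenyl-1-(methoxymethoxy)-5-methyl-2-(propan-2-yl)cyclopentane-1-carboxylate | C[Si](C)(C)OC(=O)[C@]1(OCOC)[C@@H](C(C)C)CC[C@]1(C)C=C | intermediate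
11 | (1S,2R,5R)-5-ethenyl-1-(methoxymethoxy)-5-methyl-2-(propan-2-yl)cyclopentane-1-carboxylic acid | OC(=O)[C@]1(OCOC)[C@@H](C(C)C)CC[C@]1(C)C=C | intermediate
12 | [(1S,2R,5R)-5-ethenyl-1-(methoxymethoxy)-5-methyl-2-(propan-2-yl)cyclopentyl]methanol | OC[C@]1(OCOC)[C@@H](C(C)C)CC[C@]1(C)C=C | intermediate
13 | [(1S,2R,5R)-5-ethenyl-1-(methoxymethoxy)-5-methyl-2-(propan-2-yl)cyclopentyl]methyl 4-methylbenzenesulfonate | Cc1ccc(cc1)S(=O)(=O)OC[C@]1(OCOC)[C@@H](C(C)C)CC[C@]1(C)C=C | intermediate
14 | B-alkyl-9-borabicyclo[3.3.1]nonane adduct of 13 (boron on C9) | Cc1ccc(cc1)S(=O)(=O)OC[C@]1(OCOC)[C@@H](C(C)C)CC[C@]1(C)CCB2C3CCCC2CCC3 | intermediate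
15 | [(1S,2R,5R)-5-(2-hydroxyethyl)-1-(methoxymethoxy)-5-methyl-2-(propan-2-yl)cyclopentyl]methyl 4-methylbenzenesulfonate | Cc1ccc(cc1)S(=O)(=O)OC[C@]1(OCOC)[C@@H](C(C)C)CC[C@]1(C)CCO | intermediate
16 | [(1S,2R,5R)-1-(methoxymethoxy)-5-methyl-5-(2-oxoethyl)-2-(propan-2-yl)cyclopentyl]methyl 4-methylbenzenesulfonate | Cc1ccc(cc1)S(=O)(=O)OC[C@]1(OCOC)[C@@H](C(C)C)CC[C@]1(C)CC=O | intermediate
17 | [(1S,2R,5R)-1-(methoxymethoxy)-5-methyl-2-(propan-2-yl)-5-(prop-2-en-1-yl)cyclopentyl]methyl 4-methylbenzenesulfonate | Cc1ccc(cc1)S(=O)(=O)OC[C@]1(OCOC)[C@@H](C(C)C)CC[C@]1(C)CC=C | intermediate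
18 | [(1S,2R,5R)-1-hydroxy-5-methyl-2-(propan-2-yl)-5-(prop-2-en-1-yl)cyclopentyl]methyl 4-methylbenzenesulfonate | Cc1ccc(cc1)S(=O)(=O)OC[C@]1(O)[C@@H](C(C)C)CC[C@]1(C)CC=C | intermediate
19 | (3S,4R,7R)-4-methyl-7-(propan-2-yl)-4-(prop-2-en-1-yl)-1-oxaspiro[2.4]heptane | C=CC[C@@]1(C)CC[C@H](C(C)C)[C@@]12CO2 | intermediate
20 | 3-chloro-2-methylprop-1-ene | C=C(C)CCl | starting material
21 | methallylmagnesium chloride | C=C(C)C[Mg]Cl | intermediate
22 | (1S,2R,5R)-2-methyl-1-(3-methylbut-3-en-1-yl)-5-(propan-2-yl)-2-(prop-2-en-1-yl)cyclopentan-1-ol | C=CC[C@@]1(C)CC[C@H](C(C)C)[C@@]1(O)CCC(C)=C | intermediate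
23 | (3R,3aS,8aR)-6,8a-dimethyl-3-(propan-2-yl)-1,2,3,4,5,8-hexahydroazulen-3a-ol | CC1=CC[C@@]2(C)CC[C@H](C(C)C)[C@@]2(O)CC1 | intermediate
24 | (1R,4R,5S,8S,9R)-8,9-epoxide of 23, oxygen cis to the C5 hydroxyl | O1[C@@H]2C[C@@]3(C)CC[C@H](C(C)C)[C@@]3(O)CC[C@]12C | intermediate
25 | (3R,3aS,6R,7R,8aR)-6,8a-dimethyl-3-(propan-2-yl)decahydroazulene-3a,6,7-triol | O[C@@H]1C[C@@]2(C)CC[C@H](C(C)C)[C@@]2(O)CC[C@@]1(C)O | intermediate
26 | 4-methoxybenzoyl chloride | COc1ccc(C(=O)Cl)cc1 | starting material
27 | (1R,3aR,5R,6R,8aS)-6,8a-dihydroxy-3a,6-dimethyl-1-(propan-2-yl)decahydroazulen-5-yl 4-methoxybenzoate | COc1ccc(C(=O)O[C@@H]2C[C@@]3(C)CC[C@H](C(C)C)[C@@]3(O)CC[C@@]2(C)O)cc1 | target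

Total step count: 17. Longest linear sequence: 17 steps, from 1.

**Steps most likely to fail**

Step 5 (nine-membered lactonisation). Intermolecular acylation may outrun closure of the strained ring, so that oligomerisation consumes the activated acid. The fallback closes the ring at the other C–O bond. Setting out from 6, a Mitsunobu macrolactonisation (PPh3, DIAD, toluene, slow addition at high dilution, 0 °C → rt) activates the primary allylic C9 hydroxyl instead of the carboxyl. The free carboxylate then displaces the oxyphosphonium group by SN2 at C9, so no activated acyl species builds up. The sequence comes back to the route directly at 8 and makes no compound outside the list (F0).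

Step 6 (ring contraction). Three things may go wrong:
- Deprotonation of the hindered C5–H may be slow.
- Silylation may go to carbon.
- Discrimination between the two boat faces by C4 may be poor when two adjacent fully substituted carbons are formed.

Step 16 (opening of the epoxide at C8). Ionisation at C8 may run ahead of attack by water. The consequences would be loss of inversion, capture of the cationic centre by the C5 hydroxyl from the upper face, proton loss or hydride shift. The fallback drops the epoxide and sets out from 23.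
- OsO4 (catalytic) with NMO in acetone–water should add from the lower face, away from the C1 methyl and the C5 hydroxyl. This gives (1R,4R,5S,8R,9S)-daucane-5,8,9-triol (overview numbering) F1, in which C8 is already correct.
- SO3·pyridine, DMSO and Et3N (Parikh–Doering oxidation) attack only the secondary C9 hydroxyl and give (1R,4R,5S,8R)-5,8-dihydroxydaucan-9-one F2.
- LiBH(s-Bu)3 in THF at −78 °C should deliver hydride to the same lower face, because the methyl groups on C8 and C1 screen the upper one. This places the C9 hydroxyl on the upper face and comes back to the route at 25.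

**Further compounds**

F0 | step 5 | none | none
F1 | step 16 | (1R,4R,5S,8R,9S)-daucane-5,8,9-triol (overview numbering) | O[C@H]1C[C@@]2(C)CC[C@H](C(C)C)[C@@]2(O)CC[C@@]1(C)O
F2 | step 16 | (1R,4R,5S,8R)-5,8-dihydroxydaucan-9-one (overview numbering) | O=C1C[C@@]2(C)CC[C@H](C(C)C)[C@@]2(O)CC[C@@]1(C)O
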